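Chain numbering: C1 (CO2H) to C20 (pyranone CH2); ring A is the tetrahydrofuran (O, C6–C9). Everything rests on cutting ring A back to a cyclobutanone. A suprafacial [2+2] addition of dichloroketene to a Z enol ether forms C7–C8 and a temporary C6–C9 bond, closes the four-membered ring and sets C6 and C7 at once; it exploits the cis C6-carbon/C7-oxygen pair beside the ring CH2 (C8) of ring A. Oxygen insertion into the temporary bond then gives the lactone of ring A. The precursor is a (Z)-4-methoxybenzyl enol ether whose allylic C5 carbinol, set by asymmetric ynone reduction, bears a bulky silyl ether next to the (E)-trisubstituted alkene.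

Key step: step 8

Remark (protecting groups): the primary C1 and C14 hydroxyls travel as TBS ethers and the secondary allylic C5 hydroxyl as the bulkier TIPS ether, so that the primary ethers come off first and the larger silyl group shields one enol ether face in step 8; the C7 oxygen keeps its PMB group until the acid is in place.
Assumption (step 5): the alkynyl group is taken to occupy the catalyst site that aryl groups occupy in aryl ketone reductions, so the (R,R) catalyst should give the (R) carbinol; the sense would be checked on 12 before going on.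

Step 1
Reactants: 1 tert-butyl(but-3-yn-1-yloxy)dimethylsilane
Product: 3 (E)-tert-butyl[(4-iodo-3-methylbut-3-en-1-yl)oxy]dimethylsilane, via alkenylalane 2 (not isolated)
Conditions: Me3Al, Cp2ZrCl2 (0.25 equiv), CH2Cl2, 0 °C to rt; then I2, THF, −30 to 0 °C
Reagents that add atoms: trimethylaluminium C[Al](C)C; iodine [I][I]
Why: Negishi zirconium-catalysed carboalumination adds methyl and aluminium syn across the terminal alkyne with methyl on the internal carbon, and iodinolysis of the alkenyl–aluminium bond with retention gives the (E)-trisubstituted vinyl iodide.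

Step 2
Reactants: 3 (E)-tert-butyl[(4-iodo-3-methylbut-3-en-1-yl)oxy]dimethylsilane
Product: 5 (E)-5-(tert-butyldimethylsilyloxy)-3-methylpent-2-enal, via alkenyllithium 4 (not isolated)
Conditions: t-BuLi (2.1 equiv), Et2O, −78 °C; DMF, −78 to 0 °C; H2O
Reagents that add atoms: N,N-dimethylformamide CN(C)C=O
Why: Lithium–iodine exchange proceeds with retention of the alkene geometry and Bouveault-type formylation of the alkenyllithium with DMF gives the enal.

Step 3
Reactants: 6 4-methoxybenzyl alcohol; 7 trichloroethylene; 5 (E)-5-(tert-butyldimethylsilyloxy)-3-methylpent-2-enal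
Product: 10 racemic (E)-7-(tert-butyldimethylsilyloxy)-1-[(4-methoxybenzyl)oxy]-5-methylhept-4-en-1-yn-3-ol, via dichlorovinyl ether 8 (not isolated), via lithium alkoxyacetylide 9 (not isolated)
Conditions: 6, KH, THF, 0 °C; 7, −50 °C to rt; n-BuLi (2.3 equiv), −78 °C; then 5, −78 °C; pH 7 buffer, kept below 25 °C
Reagents that add atoms: none
Why: The Greene ynol ether synthesis (alkoxide substitution on trichloroethylene, then elimination and chlorine–lithium exchange) generates the lithium alkoxyacetylide in the flask, which adds 1,2 to the enal to give the carbinol, racemic at this point.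

Step 4
Reactants: 10 racemic (E)-7-(tert-butyldimethylsilyloxy)-1-[(4-methoxybenzyl)oxy]-5-methylhept-4-en-1-yn-3-ol
Product: 11 (E)-7-(tert-butyldimethylsilyloxy)-1-[(4-methoxybenzyl)oxy]-5-methylhept-4-en-1-yn-3-one
Conditions: MnO2 (activated, excess), CH2Cl2, rt
Reagents that add atoms: none
Why: The carbinol is both allylic and propargylic, so neutral MnO2 oxidation should give the cross-conjugated ynone without touching the acid-labile ynol ether.

Step 5
Reactants: 11 (E)-7-(tert-butyldimethylsilyloxy)-1-[(4-methoxybenzyl)oxy]-5-methylhept-4-en-1-yn-3-one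
Product: 12 (3R,4E)-7-(tert-butyldimethylsilyloxy)-1-[(4-methoxybenzyl)oxy]-5-methylhept-4-en-1-yn-3-ol
Conditions: Ru[(R,R)-TsDPEN](p-cymene) (5 mol %), i-PrOH, rt
Reagents that add atoms: none
Why: Noyori asymmetric transfer hydrogenation reduces the ynone carbonyl chemoselectively under neutral conditions, hydride being delivered to the carbonyl face fixed by the alkynyl group sitting in the catalyst's π-recognition site, which with the (R,R) catalyst should set the C5 carbinol as R.

Step 6
Reactants: 12 (3R,4E)-7-(tert-butyldimethylsilyloxy)-1-[(4-methoxybenzyl)oxy]-5-methylhept-4-en-1-yn-3-ol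
Product: 13 (3R,4E)-7-(tert-butyldimethylsilyloxy)-1-[(4-methoxybenzyl)oxy]-5-methyl-3-(triisopropylsilyloxy)hept-4-en-1-yne
Conditions: TIPSOTf, 2,6-lutidine (excess), CH2Cl2, −78 °C
Reagents that add atoms: triisopropylsilyl trifluoromethanesulfonate CC(C)[Si](OS(=O)(=O)C(F)(F)F)(C(C)C)C(C)C
Why: Silylation of the hindered secondary alcohol with the silyl triflate under base-buffered conditions should leave the ynol ether intact and installs the bulky group that later shields one enol ether face.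

Step 7
Reactants: 13 (3R,4E)-7-(tert-butyldimethylsilyloxy)-1-[(4-methoxybenzyl)oxy]-5-methyl-3-(triisopropylsilyloxy)hept-4-en-1-yne
Product: 14 (1Z,3R,4E)-7-(tert-butyldimethylsilyloxy)-1-[(4-methoxybenzyl)oxy]-5-methyl-3-(triisopropylsilyloxy)hepta-1,4-diene
Conditions: H2 (1 atm), Pd/CaCO3 poisoned with Pb(OAc)2, quinoline, hexane/EtOAc, rt
Reagents that add atoms: none
Why: Lindlar semihydrogenation adds hydrogen syn to the alkyne and stops at the Z enol ether, the trisubstituted alkene and the benzylic ether being inert to the poisoned catalyst.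

Step 8
Reactants: 14 (1Z,3R,4E)-7-(tert-butyldimethylsilyloxy)-1-[(4-methoxybenzyl)oxy]-5-methyl-3-(triisopropylsilyloxy)hepta-1,4-diene; 15 trichloroacetyl chloride
Product: 17 (3S,4S)-2,2-dichloro-3-[(4-methoxybenzyl)oxy]-4-[(1R,2E)-5-(tert-butyldimethylsilyloxy)-3-methyl-1-(triisopropylsilyloxy)pent-2-en-1-yl]cyclobutan-1-one, via dichloroketene 16 (not isolated)
Conditions: Zn–Cu couple, 15 (slow addition), Et2O/DME, 0 °C to rt
Reagents that add atoms: none
Why: Zinc dechlorinates the acid chloride to dichloroketene, which adds to the electron-rich enol ether in a concerted but asynchronous [2+2] cycloaddition in which nucleophilic C6 attacks the ketene carbonyl carbon (the temporary C6–C9 bond) and the CCl2 carbon bonds to the oxygen-bearing C7 (the C7–C8 bond). The closest known reaction type is the dichloroketene–enol ether cycloaddition used for 3-alkoxycyclobutanones and, after ring expansion, 3-alkoxy-γ-lactones. The four-membered ring is closed by the cycloaddition itself, suprafacially on the enol ether, so the Z geometry becomes the cis C6/C7 relationship. The absolute sense at C6 and C7 is relayed from C5: allylic 1,3-strain with the cis benzyloxy group holds the C5–H bond in the alkene plane, and the ketene approaches the face anti to the triisopropylsilyloxy group. The step needs regioselectivity, secured by the polarisation of the enol ether, chemoselectivity over the trisubstituted alkene, secured by the far higher nucleophilicity of the enol ether, and survival of the acid-labile substrate, for which DME ties up the zinc dichloride formed.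

Step 9
Reactants: 17 (3S,4S)-2,2-dichloro-3-[(4-methoxybenzyl)oxy]-4-[(1R,2E)-5-(tert-butyldimethylsilyloxy)-3-methyl-1-(triisopropylsilyloxy)pent-2-en-1-yl]cyclobutan-1-one
Product: 18 (2S,3R)-3-[(4-methoxybenzyl)oxy]-2-[(1R,2E)-5-(tert-butyldimethylsilyloxy)-3-methyl-1-(triisopropylsilyloxy)pent-2-en-1-yl]cyclobutan-1-one
Conditions: Zn–Cu couple, NH4Cl, MeOH, rt
Reagents that add atoms: none
Why: Reductive dechlorination of the α,α-dichloroketone by zinc through the zinc enolate removes both chlorines under near-neutral conditions that should not epimerise the cis ring substituents.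

Step 10
Reactants: 18 (2S,3R)-3-[(4-methoxybenzyl)oxy]-2-[(1R,2E)-5-(tert-butyldimethylsilyloxy)-3-methyl-1-(triisopropylsilyloxy)pent-2-en-1-yl]cyclobutan-1-one
Product: 19 (4R,5S)-4-[(4-methoxybenzyl)oxy]-5-[(1R,2E)-5-(tert-butyldimethylsilyloxy)-3-methyl-1-(triisopropylsilyloxy)pent-2-en-1-yl]dihydrofuran-2(3H)-one
Conditions: 30% H2O2, AcOH, 0 to 10 °C
Reagents that add atoms: hydrogen peroxide OO
Why: Strain-driven Baeyer–Villiger oxidation of the cyclobutanone with hydrogen peroxide, which does not epoxidise the trisubstituted alkene, inserts oxygen into the temporary C6–C9 bond with migration of the more substituted C6 and retention of its configuration.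

Step 11
Reactants: 20 tert-butyldimethyl(prop-2-yn-1-yloxy)silane; 21 oxirane
Product: 23 5-(tert-butyldimethylsilyloxy)pent-3-yn-1-ol, via lithium acetylide 22 (not isolated)
Conditions: n-BuLi, THF, −78 °C; BF3·OEt2; 21, −78 °C
Reagents that add atoms: none
Why: Yamaguchi–Hirao opening of the epoxide by the lithium acetylide under BF3 activation gives the homopropargylic alcohol.

Step 12
Reactants: 23 5-(tert-butyldimethylsilyloxy)pent-3-yn-1-ol
Product: 24 tert-butyl[(5-iodopent-2-yn-1-yl)oxy]dimethylsilane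
Conditions: I2, PPh3, imidazole, CH2Cl2, 0 °C
Reagents that add atoms: iodine [I][I]
Why: Appel-type iodination converts the primary alcohol into the iodide through its alkoxyphosphonium salt.

Step 13
Reactants: 24 tert-butyl[(5-iodopent-2-yn-1-yl)oxy]dimethylsilane; 19 (4R,5S)-4-[(4-methoxybenzyl)oxy]-5-[(1R,2E)-5-(tert-butyldimethylsilyloxy)-3-methyl-1-(triisopropylsilyloxy)pent-2-en-1-yl]dihydrofuran-2(3H)-one
Product: 26 ring A lactol (5R,6S,7R; C9 hemiketal as anomeric mixture) bearing the 5-(tert-butyldimethylsilyloxy)pent-3-yn-1-yl chain at C9, via alkyllithium 25 (not isolated)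
Conditions: 24 (1.4 equiv), t-BuLi (2.8 equiv), Et2O/pentane, −78 °C; then 19, −78 °C; AcOH quench at −78 °C
Reagents that add atoms: none
Why: Lithium–iodine exchange gives the primary homopropargylic alkyllithium, which adds only once to the lactone carbonyl because the tetrahedral lithium lactolate persists at −78 °C until the cold quench.

Step 14
Reactants: 26 ring A lactol (5R,6S,7R; anomeric mixture)
Product: 27 ring A tetrahydrofuran (5R,6S,7R,9R) with C1 OTBS, C5 OTIPS, C7 OPMB and the C9 5-(tert-butyldimethylsilyloxy)pent-3-yn-1-yl chain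
Conditions: Et3SiH, BF3·OEt2, CH2Cl2, −78 to −50 °C
Reagents that add atoms: none
Why: Lewis-acid ionisation to the five-membered oxocarbenium ion and silane reduction (reductive etherification) should deliver hydride by inside attack on the envelope with the C7 alkoxy group pseudoaxial (Woerpel model), that is cis to the C7 oxygen, which sets C9 as R with its side chain trans to the C6 substituent.

Step 15
Reactants: 27 ring A tetrahydrofuran (5R,6S,7R,9R) with C1 OTBS and C14 OTBS
Product: 28 (5R,6S,7R,9R)-C1,C14-diol (C12–C13 alkyne; C5 OTIPS; C7 OPMB)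
Conditions: HF·pyridine, pyridine, THF, 0 °C to rt
Reagents that add atoms: none
Why: Pyridine-buffered fluoride cleaves the two primary TBS ethers much faster than the hindered secondary TIPS ether, a standard selective desilylation.

Step 16
Reactants: 28 (5R,6S,7R,9R)-C1,C14-diol
Product: 30 (12Z)-12-chloro-C12=C13 allylic alcohol (C14 OH and C1 OH free), via alkenylalanate 29 (not isolated)
Conditions: NaAlH2(OCH2CH2OMe)2 (4 equiv), THF, 0 °C to rt; then NCS, −78 to −20 °C
Reagents that add atoms: N-chlorosuccinimide O=C1CCC(=O)N1Cl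
Why: Hydroxyl-directed trans-hydroalumination of the propargylic alcohol places aluminium on C12 in a five-membered alkoxyalanate and chlorinolysis with retention gives the (Z)-3-chloroallylic alcohol with chlorine cis to C14.

Step 17
Reactants: 30 (12Z)-12-chloro-C12=C13 allylic alcohol
Product: 31 (12Z)-12,14-dichloride (C1 OH free)
Conditions: NCS, Me2S (2.5 equiv each), CH2Cl2, −20 to 0 °C; brine work-up
Reagents that add atoms: N-chlorosuccinimide O=C1CCC(=O)N1Cl
Why: Corey–Kim chlorination turns only the allylic alcohol into the chloride by SN2 collapse of its alkoxysulfonium salt, whereas the saturated primary C1 alcohol is returned on aqueous work-up.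

Step 18
Reactants: 31 (12Z)-12,14-dichloride; 32 prop-2-yn-1-ol
Product: 33 (12Z)-skipped enyne (C14 CH2 joined to C15≡C16–C20H2OH; C1 OH free)
Conditions: CuI, NaI, K2CO3, DMF, rt
Reagents that add atoms: none
Why: Copper acetylide alkylation of the allylic halide, activated by in situ Finkelstein exchange, at its unhindered CH2 terminus gives the skipped enyne with the chloroalkene geometry unchanged.

Step 19
Reactants: 33 (12Z)-skipped enyne
Product: 34 (12Z,15Z)-16-(tributylstannyl) allylic alcohol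
Conditions: Bu3SnH, [Cp*RuCl]4 (3 mol %), CH2Cl2, rt
Reagents that add atoms: tributyltin hydride CCCC[SnH](CCCC)CCCC
Why: Ruthenium-catalysed trans-hydrostannation steered by the propargylic hydroxyl places tin on C16 next to the OH and hydrogen on C15 anti to it, which fixes the trisubstituted alkene geometry with C14 cis to tin.

Step 20
Reactants: 34 (12Z,15Z)-16-(tributylstannyl) allylic alcohol; 35 ethyl (Z)-3-iodoacrylate
Product: 37 ring B pyranone (5-alkylidene-5,6-dihydropyran-2-one; C1 OH free; C5 OTIPS; C7 OPMB), via hydroxy dienoate 36 (not isolated)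
Conditions: Pd(PPh3)4 (10 mol %), copper thiophene-2-carboxylate Cu(O2CC4H3S), [NBu4][Ph2PO2], DMF, rt; then PPTS (cat.), CH2Cl2, rt
Reagents that add atoms: none
Why: Copper-assisted Stille coupling with retention at both alkenyl partners gives the (2Z,4E)-dienoate, whose Z ester is held next to the C20 hydroxyl and lactonises to ring B.

Step 21
Reactants: 37 ring B pyranone with C1 OH free
Product: 39 C1 carboxylic acid (C5 OTIPS; C7 OPMB), via aldehyde 38 (not isolated)
Conditions: TEMPO (0.2 equiv), PhI(OAc)2 (2.5 equiv), MeCN/H2O, 0 °C to rt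
Reagents that add atoms: water O
Why: Oxoammonium (TEMPO) oxidation of the only free alcohol to the aldehyde and of its hydrate to the acid runs under near-neutral conditions that should not move the β,γ-alkene into conjugation.

Step 22
Reactants: 39 C1 carboxylic acid (C5 OTIPS; C7 OPMB)
Product: 40 C7 alcohol (C5 OTIPS) carboxylic acid
Conditions: DDQ, CH2Cl2/pH 7 buffer, 0 °C
Reagents that add atoms: none
Why: Oxidative cleavage of the electron-rich benzyl ether by DDQ through its benzylic oxocarbenium ion frees the C7 hydroxyl without affecting the silyl ether, the alkenes or the lactone.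

Step 23
Reactants: 40 C7 alcohol (C5 OTIPS) carboxylic acid
Product: 41 CNP0180366.1
Conditions: HF·pyridine, THF, 0 °C to rt
Reagents that add atoms: none
Why: Fluoride-mediated cleavage of the remaining secondary TIPS ether under mildly acidic conditions spares the base-sensitive dienyl lactone and skipped diene and gives the target.

Compound list
1 | tert-butyl(but-3-yn-1-yloxy)dimethylsilane | C#CCCO[Si](C)(C)C(C)(C)C | starting material
2 | [(E)-4-(tert-butyldimethylsilyloxy)-2-methylbut-1-en-1-yl]dimethylalane | C/C(=C\[Al](C)C)CCO[Si](C)(C)C(C)(C)C | intermediate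
3 | (E)-tert-butyl[(4-iodo-3-methylbut-3-en-1-yl)oxy]dimethylsilane | C/C(=C\I)CCO[Si](C)(C)C(C)(C)C | intermediate
4 | [(E)-4-(tert-butyldimethylsilyloxy)-2-methylbut-1-en-1-yl]lithium | C/C(=C\[Li])CCO[Si](C)(C)C(C)(C)C | intermediate
5 | (E)-5-(tert-butyldimethylsilyloxy)-3-methylpent-2-enal | C/C(=C\C=O)CCO[Si](C)(C)C(C)(C)C | intermediate
6 | 4-methoxybenzyl alcohol | COc1ccc(CO)cc1 | starting material
7 | trichloroethylene | ClC=C(Cl)Cl | starting material
8 | (E)-1-[(1,2-dichlorovinyl)oxymethyl]-4-methoxybenzene | COc1ccc(CO/C(Cl)=C\Cl)cc1 | intermediate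
9 | lithium 2-[(4-methoxybenzyl)oxy]ethynide | COc1ccc(COC#C[Li])cc1 | intermediate
10 | racemic (E)-7-(tert-butyldimethylsilyloxy)-1-[(4-methoxybenzyl)oxy]-5-methylhept-4-en-1-yn-3-ol | C/C(=C\C(O)C#COCc1ccc(OC)cc1)CCO[Si](C)(C)C(C)(C)C | intermediate
11 | (E)-7-(tert-butyldimethylsilyloxy)-1-[(4-methoxybenzyl)oxy]-5-methylhept-4-en-1-yn-3-one | C/C(=C\C(=O)C#COCc1ccc(OC)cc1)CCO[Si](C)(C)C(C)(C)C | intermediate
12 | (3R,4E)-7-(tert-butyldimethylsilyloxy)-1-[(4-methoxybenzyl)oxy]-5-methylhept-4-en-1-yn-3-ol | C/C(=C\[C@@H](O)C#COCc1ccc(OC)cc1)CCO[Si](C)(C)C(C)(C)C | intermediate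
13 | (3R,4E)-7-(tert-butyldimethylsilyloxy)-1-[(4-methoxybenzyl)oxy]-5-methyl-3-(triisopropylsilyloxy)hept-4-en-1-yne | C/C(=C\[C@@H](O[Si](C(C)C)(C(C)C)C(C)C)C#COCc1ccc(OC)cc1)CCO[Si](C)(C)C(C)(C)C | intermediate
14 | (1Z,3R,4E)-7-(tert-butyldimethylsilyloxy)-1-[(4-methoxybenzyl)oxy]-5-methyl-3-(triisopropylsilyloxy)hepta-1,4-diene | C/C(=C\[C@@H](O[Si](C(C)C)(C(C)C)C(C)C)/C=C\OCc1ccc(OC)cc1)CCO[Si](C)(C)C(C)(C)C | intermediate
15 | trichloroacetyl chloride | ClC(=O)C(Cl)(Cl)Cl | starting material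
16 | dichloroketene | ClC(Cl)=C=O | intermediate
17 | (3S,4S)-2,2-dichloro-3-[(4-methoxybenzyl)oxy]-4-[(1R,2E)-5-(tert-butyldimethylsilyloxy)-3-methyl-1-(triisopropylsilyloxy)pent-2-en-1-yl]cyclobutan-1-one (ring substituents cis) | C/C(=C\[C@@H](O[Si](C(C)C)(C(C)C)C(C)C)[C@H]1C(=O)C(Cl)(Cl)[C@H]1OCc2ccc(OC)cc2)CCO[Si](C)(C)C(C)(C)C | intermediate
18 | (2S,3R)-3-[(4-methoxybenzyl)oxy]-2-[(1R,2E)-5-(tert-butyldimethylsilyloxy)-3-methyl-1-(triisopropylsilyloxy)pent-2-en-1-yl]cyclobutan-1-one | C/C(=C\[C@@H](O[Si](C(C)C)(C(C)C)C(C)C)[C@H]1C(=O)C[C@H]1OCc2ccc(OC)cc2)CCO[Si](C)(C)C(C)(C)C | intermediate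
19 | (4R,5S)-4-[(4-methoxybenzyl)oxy]-5-[(1R,2E)-5-(tert-butyldimethylsilyloxy)-3-methyl-1-(triisopropylsilyloxy)pent-2-en-1-yl]dihydrofuran-2(3H)-one | C/C(=C\[C@@H](O[Si](C(C)C)(C(C)C)C(C)C)[C@H]1OC(=O)C[C@H]1OCc2ccc(OC)cc2)CCO[Si](C)(C)C(C)(C)C | intermediate
20 | tert-butyldimethyl(prop-2-yn-1-yloxy)silane | C#CCO[Si](C)(C)C(C)(C)C | starting material
21 | oxirane | C1CO1 | starting material
22 | [3-(tert-butyldimethylsilyloxy)prop-1-yn-1-yl]lithium | [Li]C#CCO[Si](C)(C)C(C)(C)C | intermediate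
23 | 5-(tert-butyldimethylsilyloxy)pent-3-yn-1-ol | OCCC#CCO[Si](C)(C)C(C)(C)C | intermediate
24 | tert-butyl[(5-iodopent-2-yn-1-yl)oxy]dimethylsilane | ICCC#CCO[Si](C)(C)C(C)(C)C | intermediate
25 | [5-(tert-butyldimethylsilyloxy)pent-3-yn-1-yl]lithium | [Li]CCC#CCO[Si](C)(C)C(C)(C)C | intermediate
26 | ring A lactol (5R,6S,7R; C9 hemiketal, anomeric mixture): C9 carries OH and the 5-(tert-butyldimethylsilyloxy)pent-3-yn-1-yl chain; C1 OTBS, C5 OTIPS, C7 OPMB | C/C(=C\[C@@H](O[Si](C(C)C)(C(C)C)C(C)C)[C@H]1OC(O)(CCC#CCO[Si](C)(C)C(C)(C)C)C[C@H]1OCc2ccc(OC)cc2)CCO[Si](C)(C)C(C)(C)C | intermediate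
27 | ring A tetrahydrofuran (5R,6S,7R,9R), 2,5-trans: C9 5-(tert-butyldimethylsilyloxy)pent-3-yn-1-yl; C1 OTBS, C5 OTIPS, C7 OPMB | C/C(=C\[C@@H](O[Si](C(C)C)(C(C)C)C(C)C)[C@H]1O[C@H](CCC#CCO[Si](C)(C)C(C)(C)C)C[C@H]1OCc2ccc(OC)cc2)CCO[Si](C)(C)C(C)(C)C | intermediate
28 | (5R,6S,7R,9R)-C1,C14-diol with C12–C13 alkyne; C5 OTIPS, C7 OPMB | C/C(=C\[C@@H](O[Si](C(C)C)(C(C)C)C(C)C)[C@H]1O[C@H](CCC#CCO)C[C@H]1OCc2ccc(OC)cc2)CCO | intermediate
29 | cyclic alkenylalanate of 28 (aluminium on C12 and bound to the C14 oxygen; disodium salt, idealised) | C/C(=C\[C@@H](O[Si](C(C)C)(C(C)C)C(C)C)[C@H]1O[C@H](CCC2=CCO[Al-]2(OCCOC)OCCOC)C[C@H]1OCc3ccc(OC)cc3)CC[O-].[Na+].[Na+] | intermediate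
30 | (5R,6S,7R,9R,12Z)-12-chloro-C12=C13 allylic alcohol (C14 OH, C1 OH free; C5 OTIPS, C7 OPMB) | C/C(=C\[C@@H](O[Si](C(C)C)(C(C)C)C(C)C)[C@H]1O[C@H](CC/C(Cl)=C/CO)C[C@H]1OCc2ccc(OC)cc2)CCO | intermediate
31 | (5R,6S,7R,9R,12Z)-12,14-dichloride (C1 OH free; C5 OTIPS, C7 OPMB) | C/C(=C\[C@@H](O[Si](C(C)C)(C(C)C)C(C)C)[C@H]1O[C@H](CC/C(Cl)=C/CCl)C[C@H]1OCc2ccc(OC)cc2)CCO | intermediate
32 | prop-2-yn-1-ol | C#CCO | starting material
33 | (5R,6S,7R,9R,12Z)-skipped enyne with C15≡C16 and C20 OH (C1 OH free; C5 OTIPS, C7 OPMB) | C/C(=C\[C@@H](O[Si](C(C)C)(C(C)C)C(C)C)[C@H]1O[C@H](CC/C(Cl)=C/CC#CCO)C[C@H]1OCc2ccc(OC)cc2)CCO | intermediate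
34 | (5R,6S,7R,9R,12Z,15Z)-16-(tributylstannyl) allylic alcohol (C20 OH, C1 OH free; C5 OTIPS, C7 OPMB) | C/C(=C\[C@@H](O[Si](C(C)C)(C(C)C)C(C)C)[C@H]1O[C@H](CC/C(Cl)=C/C/C=C(/CO)[Sn](CCCC)(CCCC)CCCC)C[C@H]1OCc2ccc(OC)cc2)CCO | intermediate
35 | ethyl (Z)-3-iodoacrylate | CCOC(=O)/C=C\I | starting material
36 | ethyl (2Z,4E)-dienoate (C17=C18 Z, C15=C16 E) with free C20 OH and C1 OH; C5 OTIPS, C7 OPMB | C/C(=C\[C@@H](O[Si](C(C)C)(C(C)C)C(C)C)[C@H]1O[C@H](CC/C(Cl)=C/C/C=C(/CO)\C=C/C(=O)OCC)C[C@H]1OCc2ccc(OC)cc2)CCO | intermediate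
37 | ring B pyranone, C1 alcohol (C5 OTIPS, C7 OPMB) | C/C(=C\[C@@H](O[Si](C(C)C)(C(C)C)C(C)C)[C@H]1O[C@H](CC/C(Cl)=C/C/C=C2\C=CC(=O)OC2)C[C@H]1OCc3ccc(OC)cc3)CCO | intermediate
38 | ring B pyranone, C1 aldehyde (C5 OTIPS, C7 OPMB) | C/C(=C\[C@@H](O[Si](C(C)C)(C(C)C)C(C)C)[C@H]1O[C@H](CC/C(Cl)=C/C/C=C2\C=CC(=O)OC2)C[C@H]1OCc3ccc(OC)cc3)CC=O | intermediate
39 | ring B pyranone, C1 carboxylic acid (C5 OTIPS, C7 OPMB) | C/C(=C\[C@@H](O[Si](C(C)C)(C(C)C)C(C)C)[C@H]1O[C@H](CC/C(Cl)=C/C/C=C2\C=CC(=O)OC2)C[C@H]1OCc3ccc(OC)cc3)CC(=O)O | intermediate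
40 | C5 triisopropylsilyl ether of the target (C7 OH free) | C/C(=C\[C@@H](O[Si](C(C)C)(C(C)C)C(C)C)[C@H]1O[C@H](CC/C(Cl)=C/C/C=C2\C=CC(=O)OC2)C[C@H]1O)CC(=O)O | intermediate
41 | CNP0180366.1: (3E,5R)-5-hydroxy-5-[(2S,3R,5R)-3-hydroxy-5-{(3Z,6E)-3-chloro-6-[6-oxo-2H-pyran-3(6H)-ylidene]hex-3-en-1-yl}tetrahydrofuran-2-yl]-3-methylpent-3-enoic acid | C/C(=C\[C@@H](O)[C@H]1O[C@H](CC/C(Cl)=C/C/C=C2\C=CC(=O)OC2)C[C@H]1O)CC(=O)O | target

Total step count: 23 steps (21 on the main line, 2 for iodide 24).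
Longest linear sequence: 21 steps (1 to 41: steps 1–10 and 13–23).

Steps most likely to fail

Step 8. The ketene may add with poor facial discrimination, or the zinc salts may ionise the doubly allylic silyl ether before cycloaddition. The fallback sets out from 14 and comes back at 19, building the lactone by reagent-controlled alkoxyallylation instead of cycloaddition. OsO4 (cat.)/NMO and then NaIO4 cleave only the electron-rich enol ether of 14 to the α-silyloxy aldehyde (2R,3E)-6-(tert-butyldimethylsilyloxy)-4-methyl-2-(triisopropylsilyloxy)hex-3-enal F1. Brown alkoxyallylboration of F1 uses the [(Z)-3-(4-methoxybenzyloxy)allyl]diisopinocampheylborane antipode that reinforces Felkin addition (made from allyl 4-methoxybenzyl ether, s-BuLi, Ipc2BOMe and BF3·OEt2). It should give (3R,4S,5R,6E)-9-(tert-butyldimethylsilyloxy)-3-[(4-methoxybenzyl)oxy]-7-methyl-5-(triisopropylsilyloxy)nona-1,6-dien-4-ol F2, with C6 and C7 syn from the Z borane and C6 anti to C5. 9-BBN and then NaOH/H2O2 hydroborate only the terminal vinyl group to (3R,4S,5R,6E)-9-(tert-butyldimethylsilyloxy)-3-[(4-methoxybenzyl)oxy]-7-methyl-5-(triisopropylsilyloxy)non-6-ene-1,4-diol F3. TEMPO/PhI(OAc)2 oxidative lactonisation of this 1,4-diol gives 19.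

Step 14. Hydride delivery to the oxocarbenium ion may be unselective, or BF3 may strip the PMB or the allylic silyl ether. The fallback sets out from 19 and comes back at 27, setting C9 by SN2 inversion of a carbinol instead of by oxocarbenium reduction. i-Bu2AlH (CH2Cl2, −78 °C) reduces 19 to the lactol (4R,5S)-4-[(4-methoxybenzyl)oxy]-5-[(1R,2E)-5-(tert-butyldimethylsilyloxy)-3-methyl-1-(triisopropylsilyloxy)pent-2-en-1-yl]tetrahydrofuran-2-ol F4. Alkyllithium 25 (2.5 equiv, Et2O, −78 °C) adds to its open aldehyde form; the polar 1,3-induction model predicts mainly the 1,3-anti product, the (5R,6S,7R,9S)-C6,C9-diol F5, whose C9 epimer would be separated. MsCl/2,4,6-collidine sulfonylates the less hindered C9 hydroxyl to give the C9 methanesulfonate of that diol F6. KN(SiMe3)2 (THF, 0 °C) then closes ring A by 5-exo-tet attack of the C6 alkoxide with inversion at C9, giving 27.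

Step 5. Hydrogen transfer to the electron-rich enynone may be slow, or the alkenyl and alkynyl groups may compete for the catalyst's recognition site and erode the enantioselectivity. The fallback sets out from 5 and comes back at 12, setting C5 by catalytic asymmetric alkynylation instead of oxidation and reduction. Acetylide 9, made as in step 3, is quenched with methanol at −78 °C to give 1-(ethynyloxymethyl)-4-methoxybenzene F7. Its alkynylzinc, formed with Me2Zn in the presence of the ProPhenol ligand antipode that delivers the R carbinol and Ph3PO (toluene, 0 °C), adds to enal 5 and gives 12 directly; enals are good substrates for this zinc alkynylation.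

Further compounds
F1 | step 8 | (2R,3E)-6-(tert-butyldimethylsilyloxy)-4-methyl-2-(triisopropylsilyloxy)hex-3-enal | C/C(=C\[C@@H](O[Si](C(C)C)(C(C)C)C(C)C)C=O)CCO[Si](C)(C)C(C)(C)C
F2 | step 8 | (3R,4S,5R,6E)-9-(tert-butyldimethylsilyloxy)-3-[(4-methoxybenzyl)oxy]-7-methyl-5-(triisopropylsilyloxy)nona-1,6-dien-4-ol | C/C(=C\[C@@H](O[Si](C(C)C)(C(C)C)C(C)C)[C@@H](O)[C@H](OCc1ccc(OC)cc1)C=C)CCO[Si](C)(C)C(C)(C)C
F3 | step 8 | (3R,4S,5R,6E)-9-(tert-butyldimethylsilyloxy)-3-[(4-methoxybenzyl)oxy]-7-methyl-5-(triisopropylsilyloxy)non-6-ene-1,4-diol | C/C(=C\[C@@H](O[Si](C(C)C)(C(C)C)C(C)C)[C@@H](O)[C@H](OCc1ccc(OC)cc1)CCO)CCO[Si](C)(C)C(C)(C)C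
F4 | step 14 | (4R,5S)-4-[(4-methoxybenzyl)oxy]-5-[(1R,2E)-5-(tert-butyldimethylsilyloxy)-3-methyl-1-(triisopropylsilyloxy)pent-2-en-1-yl]tetrahydrofuran-2-ol (anomeric mixture) | C/C(=C\[C@@H](O[Si](C(C)C)(C(C)C)C(C)C)[C@H]1OC(O)C[C@H]1OCc2ccc(OC)cc2)CCO[Si](C)(C)C(C)(C)C
F5 | step 14 | (5R,6S,7R,9S)-C6,C9-diol (open chain; C1 OTBS, C5 OTIPS, C7 OPMB, C14 OTBS, C12–C13 alkyne) | C/C(=C\[C@@H](O[Si](C(C)C)(C(C)C)C(C)C)[C@@H](O)[C@H](OCc1ccc(OC)cc1)C[C@@H](O)CCC#CCO[Si](C)(C)C(C)(C)C)CCO[Si](C)(C)C(C)(C)C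
F6 | step 14 | C9 methanesulfonate of the (5R,6S,7R,9S)-C6,C9-diol | C/C(=C\[C@@H](O[Si](C(C)C)(C(C)C)C(C)C)[C@@H](O)[C@H](OCc1ccc(OC)cc1)C[C@@H](OS(C)(=O)=O)CCC#CCO[Si](C)(C)C(C)(C)C)CCO[Si](C)(C)C(C)(C)C
F7 | step 5 | 1-(ethynyloxymethyl)-4-methoxybenzene | COc1ccc(COC#C)cc1
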